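The 14-membered carbocycle (ring A) is closed at C12–C13 (cembrane numbering) by a nickel-catalysed reductive epoxide–alkyne macrocyclisation. The step exploits the homoallylic alcohol array C14(OH)–C13H2–C12(CH3)=C11H of ring A. The seco precursor carries a terminal C13–C14 epoxide on the trans-γ-lactone (ring B) and a C11≡C12 methyl alkyne. One operation should forge the ring, the (E)-trisubstituted olefin and the free C14 carbinol. The precursor comes from a vinylogous Mukaiyama aldol (C6), a chromium-mediated, lactone-templated allylation (C1, C2) and a translactonisation. The exo-methylene is masked as its dimethylamine adduct during the nickel step.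

Key step: step 15

Numbering: cembrane positions are used throughout: C1 (lactone β-carbon, ring fusion), C2 (lactone O–CH), C3=C4(CH3), C5, C6 (OAc), C7=C8(CH3), C9, C10, C11=C12(CH3), C13, C14 (OH), C15 (lactone α-carbon), C16 (C=O), C17 (exo-methylene). The target is (1S,2S,6S,14S).

Remark: the (S,S)-antipode of the bisphosphoramide catalyst is assumed to direct the dienolate to the Si face of the enynal in the vinylogous aldol (S carbinol); if the sense proves opposite, the (R,R)-antipode is used.

Remark: 5-bromopent-2-yne and (R)-but-3-ene-1,2-diol are taken as purchasable; otherwise they follow in one operation from pent-3-yn-1-ol (CBr4, PPh3) and from butadiene monoepoxide (hydrolytic kinetic resolution).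

Step 1
Reactants: 1 5-bromopent-2-yne; 2 ethyl but-2-ynoate
Product: 5 ethyl (E)-3-methyloct-2-en-6-ynoate, via pent-3-ynylmagnesium bromide 3 (not isolated), via pent-3-ynylcopper 4 (not isolated)
Conditions: Mg, THF, rt; CuI, THF, −40 °C; then 2, −78 °C; aq NH4Cl
Reagents that add atoms: none
Why: Syn-carbocupration of the 2-alkynoate by the alkylcopper at −78 °C places the pent-3-ynyl group trans to the ester, so protonation should give the (E)-3-methyl enoate (conjugate carbocupration of an ynoate).

Step 2
Reactants: 5 ethyl (E)-3-methyloct-2-en-6-ynoate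
Product: 6 (E)-3-methyloct-2-en-6-yn-1-ol
Conditions: i-Bu2AlH (2.2 equiv), CH2Cl2, −78 °C; aq potassium sodium tartrate
Reagents that add atoms: none
Why: 1,2-Reduction of the enoate by i-Bu2AlH should give the allylic alcohol without touching the alkyne or the olefin geometry (ester reduction).

Step 3
Reactants: 6 (E)-3-methyloct-2-en-6-yn-1-ol
Product: 7 (E)-3-methyloct-2-en-6-ynal
Conditions: MnO2 (excess), CH2Cl2, rt
Reagents that add atoms: none
Why: MnO2 oxidises the allylic alcohol chemoselectively to the enal with retention of the olefin geometry (allylic oxidation).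

Step 4
Reactants: 8 ethyl 3-methylbut-2-enoate
Product: 9 tert-butyl[(1-ethoxy-3-methylbuta-1,3-dien-1-yl)oxy]dimethylsilane (mixture of ketene acetal isomers)
Conditions: LiN(i-Pr)2, THF, −78 °C; then t-BuMe2SiCl, DMPU, −78 °C to rt
Reagents that add atoms: tert-butyldimethylsilyl chloride, CC(C)(C)[Si](C)(C)Cl
Why: Kinetic γ-deprotonation of the senecioate and O-silylation of the extended enolate should give the silyl dienol ether (silyl ketene acetal formation).

Step 5
Reactants: 7 (E)-3-methyloct-2-en-6-ynal; 9 silyl dienol ether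
Product: 10 ethyl (5S,2E,6E)-5-hydroxy-3,7-dimethyldodeca-2,6-dien-10-ynoate
Conditions: SiCl4 (1.1 equiv), (S,S)-bisphosphoramide (two (S)-N,N'-dimethyl-1,1'-binaphthyl-2,2'-diamine phosphoramide units linked by N,N'-dimethylpentane-1,5-diamine, 5 mol %), i-Pr2NEt (10 mol %), CH2Cl2, −78 °C; aq NaHCO3
Reagents that add atoms: none
Why: The chiral phosphoramide-bound trichlorosilyl cation activates the aldehyde and the dienolate attacks through its γ-carbon on the Si face, which should set C6 (S) and give the (E)-enoate (Lewis-base-catalysed vinylogous Mukaiyama aldol).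

Step 6
Reactants: 10 ethyl (5S,2E,6E)-5-hydroxy-3,7-dimethyldodeca-2,6-dien-10-ynoate
Product: 11 (5S,2E,6E)-3,7-dimethyldodeca-2,6-dien-10-yne-1,5-diol
Conditions: i-Bu2AlH (3.5 equiv), CH2Cl2, −78 to 0 °C; aq potassium sodium tartrate
Reagents that add atoms: none
Why: i-Bu2AlH should reduce the enoate to the primary allylic alcohol and leave the carbinol stereocentre untouched (ester reduction).

Step 7
Reactants: 11 (5S,2E,6E)-3,7-dimethyldodeca-2,6-dien-10-yne-1,5-diol
Product: 12 (5S,2E,6E)-5-hydroxy-3,7-dimethyldodeca-2,6-dien-10-ynal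
Conditions: TEMPO (2,2,6,6-tetramethylpiperidin-1-oxyl, 10 mol %), PhI(OAc)2 (1.1 equiv), CH2Cl2, rt
Reagents that add atoms: none
Why: The oxoammonium oxidant reacts much faster with the primary allylic alcohol than with the secondary one, so the hydroxy enal should form selectively (TEMPO/PhI(OAc)2 oxidation).

Step 8
Reactants: 12 (5S,2E,6E)-5-hydroxy-3,7-dimethyldodeca-2,6-dien-10-ynal
Product: 13 (5S,2E,6E)-3,7-dimethyl-1-oxododeca-2,6-dien-10-yn-5-yl acetate
Conditions: Ac2O, pyridine, 4-(dimethylamino)pyridine (5 mol %), CH2Cl2, 0 °C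
Reagents that add atoms: acetic anhydride, CC(=O)OC(C)=O
Why: Acylation of the only hydroxyl installs the C6 acetate of the target before any step that would no longer distinguish it from the C14 hydroxyl (esterification).

Step 9
Reactants: 14 2-(bromomethyl)acrylic acid; 15 (R)-but-3-ene-1,2-diol
Product: 17 (R)-2-hydroxybut-3-en-1-yl 2-(bromomethyl)acrylate, via acid chloride 16 (not isolated)
Conditions: (COCl)2, DMF (cat.), CH2Cl2, 0 °C; then 15, 2,4,6-collidine, CH2Cl2, −78 °C
Reagents that add atoms: none
Why: With the hindered base at −78 °C the acid chloride should acylate the primary hydroxyl selectively over the secondary allylic one, and collidine does not alkylate the allylic bromide (selective acylation).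

Step 10
Reactants: 17 (R)-2-hydroxybut-3-en-1-yl 2-(bromomethyl)acrylate
Product: 18 (R)-2-[(tert-butyldimethylsilyl)oxy]but-3-en-1-yl 2-(bromomethyl)acrylate
Conditions: t-BuMe2SiOTf, 2,6-lutidine, CH2Cl2, −78 °C
Reagents that add atoms: tert-butyldimethylsilyl triflate, CC(C)(C)[Si](C)(C)OS(=O)(=O)C(F)(F)F
Why: Silylation protects the future C14 oxygen so that only the C2 hydroxyl can later take part in acyl transfer (silyl ether formation).

Step 11
Reactants: 18 (R)-2-[(tert-butyldimethylsilyl)oxy]but-3-en-1-yl 2-(bromomethyl)acrylate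
Product: 19 (R)-3-(bromomethyl)-5-[(tert-butyldimethylsilyl)oxy]-5,6-dihydro-2H-pyran-2-one
Conditions: second-generation Grubbs catalyst (5 mol %), CH2Cl2 (0.01 M), 40 °C
Reagents that add atoms: none
Why: Ring-closing metathesis of the acrylate of a homoallylic alcohol should give the six-membered unsaturated lactone with loss of ethene, the allylic bromide being tolerated (ring-closing olefin metathesis).

Step 12
Reactants: 13 (5S,2E,6E)-3,7-dimethyl-1-oxododeca-2,6-dien-10-yn-5-yl acetate; 19 (R)-3-(bromomethyl)-5-[(tert-butyldimethylsilyl)oxy]-5,6-dihydro-2H-pyran-2-one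
Product: 22 (4R,5S)-5-[(1E,4S,5E)-4-acetoxy-2,6-dimethylundeca-1,5-dien-9-yn-1-yl]-4-[(1R)-1-[(tert-butyldimethylsilyl)oxy]-2-hydroxyethyl]-3-methylenedihydrofuran-2(3H)-one, via allylchromium dichloride 20 (not isolated), via δ-lactone adduct 21 (not isolated)
Conditions: CrCl2 (3 equiv), THF, 0 °C to rt; aq NH4Cl; then pyridinium p-toluenesulfonate (cat.), CH2Cl2, rt
Reagents that add atoms: none
Why: In this Nozaki–Hiyama (Barbier-type) allylation divalent chromium converts 19 into allylchromium 20, whose ring holds the C1 substituent trans to the CH2–Cr carbon, so addition to 13 through a chair transition state on the face opposite to the silyloxy group should set C1 and C2 (anti, both relayed from C14), after which acid-catalysed acyl transfer to the new secondary hydroxyl turns δ-lactone 21 into the more stable trans-disubstituted γ-lactone 22.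

Step 13
Reactants: 22 γ-lactone alcohol
Product: 24 (4R,5S)-5-[(1E,4S,5E)-4-acetoxy-2,6-dimethylundeca-1,5-dien-9-yn-1-yl]-3-methylene-4-[(2R)-oxiran-2-yl]dihydrofuran-2(3H)-one, via primary mesylate 23 (not isolated)
Conditions: MsCl, Et3N, CH2Cl2, 0 °C; then Bu4NF, THF, 0 °C
Reagents that add atoms: none
Why: Mesylation of the only free (primary) hydroxyl followed by fluoride desilylation releases the C14 alkoxide, which should close the terminal epoxide by 3-exo-tet displacement with retention at C14 (intramolecular Williamson epoxide closure).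

Step 14
Reactants: 24 epoxy α-methylene lactone
Product: 25 (3S,4R,5S)-5-[(1E,4S,5E)-4-acetoxy-2,6-dimethylundeca-1,5-dien-9-yn-1-yl]-3-[(dimethylamino)methyl]-4-[(2R)-oxiran-2-yl]dihydrofuran-2(3H)-one (expected trans,trans epimer drawn; either epimer serves)
Conditions: Me2NH (2 M in THF, 1.5 equiv), THF, 0 °C
Reagents that add atoms: dimethylamine, CNC
Why: Aza-Michael addition to the exo-methylene lactone is far faster at 0 °C than aminolysis of the epoxide or the acetate and masks the acrylate for the nickel step; the new α-centre is removed again in step 16 (conjugate addition).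

Step 15
Reactants: 25 amine-masked epoxy alkyne
Product: 26 (1S,2S,6S,14S,15S)-6-acetoxy-17-(dimethylamino)-14-hydroxycembra-3E,7E,11E-trien-16,2-olide (cembrane numbering)
Conditions: Ni(cod)2 (20 mol %), PBu3 (40 mol %), Et3B (4 equiv), THF, rt, slow addition of 25 (final 0.005 M)
Reagents that add atoms: none
Why: Zerovalent nickel (bis(1,5-cyclooctadiene)nickel with the small phosphine PBu3) joins the alkyne and the terminal epoxide by oxidative addition into the less hindered C13–O bond and syn-insertion of the alkyne (C13 to C12, nickel to C11), and Et3B then cleaves the Ni–O bond as a boron alkoxide and, through ethyl transfer, β-hydride elimination and C11–H reductive elimination, delivers hydrogen cis to C13. The closest known reaction type is the nickel-catalysed reductive coupling of alkynes with epoxides, which is established for ring closures, large rings included. Ring A is closed in a 14-endo-dig mode with respect to the alkyne and by endo opening of the epoxide at its terminal carbon. No sp3 stereocentre is created: C14 keeps the epoxide configuration because only the C13–O bond breaks, and the (E)-geometry of C11=C12 follows from the syn addition of C13 and H. The step needs C12-over-C11 regioselectivity, which the small methyl group on C12 with the small phosphine (larger substituent next to nickel) and the lower strain of a 14-membered endocyclic (E)-olefin against a 13-membered ring with an exocyclic ethylidene should secure, and C13-over-C14 selectivity, which the terminal epoxide secures. Chemoselectivity over the trisubstituted olefins and the allylic esters should follow from the much stronger binding of the alkyne to nickel, and the acrylate is out of play because it is masked as the amine adduct.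

Step 16
Reactants: 26 macrocyclic amine adduct
Product: 28 kericembrenolide D, (1S,2S,6S,14S)-6-acetoxy-14-hydroxycembra-3E,7E,11E,15(17)-tetraen-16,2-olide, via trimethylammonium iodide 27 (not isolated)
Conditions: MeI (excess), THF/MeOH, rt; then aq NaHCO3, rt
Reagents that add atoms: none
Why: Exhaustive N-methylation gives quaternary salt 27, whose mild base-induced β-elimination (Hofmann-type, E1cB) should regenerate the exo-methylene lactone without touching the acetate or the free C14 hydroxyl.

Compound list
1 | 5-bromopent-2-yne | CC#CCCBr | starting material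
2 | ethyl but-2-ynoate | CC#CC(=O)OCC | starting material
3 | pent-3-ynylmagnesium bromide | CC#CCC[Mg]Br | intermediate
4 | pent-3-ynylcopper (MgBrI complex) | CC#CCC[Cu] | intermediate
5 | ethyl (E)-3-methyloct-2-en-6-ynoate | CCOC(=O)/C=C(\C)CCC#CC | intermediate
6 | (E)-3-methyloct-2-en-6-yn-1-ol | OC/C=C(\C)CCC#CC | intermediate
7 | (E)-3-methyloct-2-en-6-ynal | O=C/C=C(\C)CCC#CC | intermediate
8 | ethyl 3-methylbut-2-enoate | CCOC(=O)C=C(C)C | starting material
9 | tert-butyl[(1-ethoxy-3-methylbuta-1,3-dien-1-yl)oxy]dimethylsilane | C=C(C)C=C(OCC)O[Si](C)(C)C(C)(C)C | intermediate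
10 | ethyl (5S,2E,6E)-5-hydroxy-3,7-dimethyldodeca-2,6-dien-10-ynoate | CCOC(=O)/C=C(\C)C[C@H](O)/C=C(\C)CCC#CC | intermediate
11 | (5S,2E,6E)-3,7-dimethyldodeca-2,6-dien-10-yne-1,5-diol | OC/C=C(\C)C[C@H](O)/C=C(\C)CCC#CC | intermediate
12 | (5S,2E,6E)-5-hydroxy-3,7-dimethyldodeca-2,6-dien-10-ynal | O=C/C=C(\C)C[C@H](O)/C=C(\C)CCC#CC | intermediate
13 | (5S,2E,6E)-3,7-dimethyl-1-oxododeca-2,6-dien-10-yn-5-yl acetate | O=C/C=C(\C)C[C@H](OC(C)=O)/C=C(\C)CCC#CC | intermediate
14 | 2-(bromomethyl)acrylic acid | OC(=O)C(=C)CBr | starting material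
15 | (R)-but-3-ene-1,2-diol | OC[C@H](O)C=C | starting material
16 | 2-(bromomethyl)acryloyl chloride | ClC(=O)C(=C)CBr | intermediate
17 | (R)-2-hydroxybut-3-en-1-yl 2-(bromomethyl)acrylate | BrCC(=C)C(=O)OC[C@H](O)C=C | intermediate
18 | (R)-2-[(tert-butyldimethylsilyl)oxy]but-3-en-1-yl 2-(bromomethyl)acrylate | BrCC(=C)C(=O)OC[C@H](O[Si](C)(C)C(C)(C)C)C=C | intermediate
19 | (R)-3-(bromomethyl)-5-[(tert-butyldimethylsilyl)oxy]-5,6-dihydro-2H-pyran-2-one | O=C1OC[C@H](O[Si](C)(C)C(C)(C)C)C=C1CBr | intermediate
20 | allylchromium dichloride derived from 19 (trivalent chromium) | O=C1OC[C@H](O[Si](C)(C)C(C)(C)C)C=C1C[Cr](Cl)Cl | intermediate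
21 | (4R,5R)-4-[(1S,2E,5S,6E)-5-acetoxy-1-hydroxy-3,7-dimethyldodeca-2,6-dien-10-yn-1-yl]-5-[(tert-butyldimethylsilyl)oxy]-3-methylenetetrahydro-2H-pyran-2-one | C=C1C(=O)OC[C@H](O[Si](C)(C)C(C)(C)C)[C@H]1[C@@H](O)/C=C(\C)C[C@H](OC(C)=O)/C=C(\C)CCC#CC | intermediate
22 | (4R,5S)-5-[(1E,4S,5E)-4-acetoxy-2,6-dimethylundeca-1,5-dien-9-yn-1-yl]-4-[(1R)-1-[(tert-butyldimethylsilyl)oxy]-2-hydroxyethyl]-3-methylenedihydrofuran-2(3H)-one | C=C1C(=O)O[C@@H](/C=C(\C)C[C@H](OC(C)=O)/C=C(\C)CCC#CC)[C@@H]1[C@@H](O[Si](C)(C)C(C)(C)C)CO | intermediate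
23 | methanesulfonate of 22 at the primary hydroxyl | C=C1C(=O)O[C@@H](/C=C(\C)C[C@H](OC(C)=O)/C=C(\C)CCC#CC)[C@@H]1[C@@H](O[Si](C)(C)C(C)(C)C)COS(C)(=O)=O | intermediate
24 | (4R,5S)-5-[(1E,4S,5E)-4-acetoxy-2,6-dimethylundeca-1,5-dien-9-yn-1-yl]-3-methylene-4-[(2R)-oxiran-2-yl]dihydrofuran-2(3H)-one | C=C1C(=O)O[C@@H](/C=C(\C)C[C@H](OC(C)=O)/C=C(\C)CCC#CC)[C@@H]1[C@@H]2CO2 | intermediate
25 | (3S,4R,5S)-5-[(1E,4S,5E)-4-acetoxy-2,6-dimethylundeca-1,5-dien-9-yn-1-yl]-3-[(dimethylamino)methyl]-4-[(2R)-oxiran-2-yl]dihydrofuran-2(3H)-one | CN(C)C[C@H]1C(=O)O[C@@H](/C=C(\C)C[C@H](OC(C)=O)/C=C(\C)CCC#CC)[C@@H]1[C@@H]2CO2 | intermediate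
26 | (1S,2S,6S,14S,15S)-6-acetoxy-17-(dimethylamino)-14-hydroxycembra-3E,7E,11E-trien-16,2-olide | CN(C)C[C@H]1C(=O)O[C@H]2/C=C(\C)C[C@H](OC(C)=O)/C=C(\C)CC/C=C(\C)C[C@H](O)[C@H]12 | intermediate
27 | N-methyl quaternary ammonium iodide of 26 | C[N+](C)(C)C[C@H]1C(=O)O[C@H]2/C=C(\C)C[C@H](OC(C)=O)/C=C(\C)CC/C=C(\C)C[C@H](O)[C@H]12.[I-] | intermediate
28 | kericembrenolide D | C=C1C(=O)O[C@H]2/C=C(\C)C[C@H](OC(C)=O)/C=C(\C)CC/C=C(\C)C[C@H](O)[C@H]12 | target

Total step count: 16. Longest linear sequence: 12 steps (steps 1, 2, 3, 5, 6, 7, 8, 12, 13, 14, 15, 16).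

Steps most likely to fail

Step 15 (key step). The alkyne may insert in the opposite sense (C13 to C11), which would close a 13-membered ring with an exocyclic ethylidene. Zerovalent nickel may also ionise the allylic acetate or the allylic lactone C–O bond. A further risk is slow intramolecular attack of the tertiary amine on the epoxide before cyclisation. The fallback fixes the regiochemistry before ring closure by replacing the alkyne with a defined alkenyl iodide, and sets out from diol 11. Hydrozirconation with excess Cp2Zr(H)Cl (equilibration places zirconium on the methyl-bearing carbon) and iodinolysis with I2 should give the (E)-iodo triene diol F1. TEMPO/PhI(OAc)2 oxidation gives hydroxy enal F2 and acetylation gives acetoxy enal F3. Chromium-mediated allylation with 19 (through 20 and the δ-lactone adduct F4) and acid-catalysed acyl transfer give the γ-lactone alcohol F5. MsCl then Bu4NF give, through the primary mesylate F6, the epoxy lactone F7, and Me2NH gives the amine adduct F8. A nickel-catalysed reductive cross-electrophile coupling of the alkenyl iodide with the terminal epoxide (NiI2, 4,4'-di-tert-butyl-2,2'-bipyridine, NaI, Et3N·HCl, Mn powder, DMPU, high dilution) then closes the same C12–C13 bond and returns to the route at 26.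

Step 12. The allylation may show poor simple or facial diastereoselectivity (an open transition state, or attack syn to the silyloxy group), or the silyloxy group may undergo β-elimination from allylchromium 20. The fallback sets out from bromide 19. Borylation with bis(pinacolato)diboron under Pd2(dba)3 catalysis (DMSO, 50 °C) should give the allylboronate F9. Thermal allylboration of 13 (toluene, 60 °C) proceeds through a strictly closed chair transition state and should give 21 after work-up; the acid-catalysed acyl transfer then returns to the route at 22.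

Step 5. The hindered β,β-disubstituted enal may give insufficient enantioselectivity or competing α-attack of the dienolate. The fallback sets out from 7 and 9. An achiral vinylogous Mukaiyama aldol with BF3·OEt2 (CH2Cl2, −78 °C) gives the racemic hydroxy ester F10, and MnO2 oxidation gives the dienone F11. Enantioselective reduction with catecholborane and (R)-2-methyl-CBS-oxazaborolidine (the alkenyl group acting as the large substituent) should deliver the S carbinol and return to the route at 10.

Further compounds
F1 | step 15 | (5S,2E,6E,10E)-11-iodo-3,7-dimethyldodeca-2,6,10-triene-1,5-diol | OC/C=C(\C)C[C@H](O)/C=C(\C)CC/C=C(\C)I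
F2 | step 15 | (5S,2E,6E,10E)-5-hydroxy-11-iodo-3,7-dimethyldodeca-2,6,10-trienal | O=C/C=C(\C)C[C@H](O)/C=C(\C)CC/C=C(\C)I
F3 | step 15 | (5S,2E,6E,10E)-11-iodo-3,7-dimethyl-1-oxododeca-2,6,10-trien-5-yl acetate | O=C/C=C(\C)C[C@H](OC(C)=O)/C=C(\C)CC/C=C(\C)I
F4 | step 15 | δ-lactone adduct, alkenyl iodide analogue of 21 | C=C1C(=O)OC[C@H](O[Si](C)(C)C(C)(C)C)[C@H]1[C@@H](O)/C=C(\C)C[C@H](OC(C)=O)/C=C(\C)CC/C=C(\C)I
F5 | step 15 | γ-lactone alcohol, alkenyl iodide analogue of 22 | C=C1C(=O)O[C@@H](/C=C(\C)C[C@H](OC(C)=O)/C=C(\C)CC/C=C(\C)I)[C@@H]1[C@@H](O[Si](C)(C)C(C)(C)C)CO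
F6 | step 15 | primary mesylate, alkenyl iodide analogue of 23 | C=C1C(=O)O[C@@H](/C=C(\C)C[C@H](OC(C)=O)/C=C(\C)CC/C=C(\C)I)[C@@H]1[C@@H](O[Si](C)(C)C(C)(C)C)COS(C)(=O)=O
F7 | step 15 | epoxy lactone, alkenyl iodide analogue of 24 | C=C1C(=O)O[C@@H](/C=C(\C)C[C@H](OC(C)=O)/C=C(\C)CC/C=C(\C)I)[C@@H]1[C@@H]2CO2
F8 | step 15 | dimethylamine adduct, alkenyl iodide analogue of 25 | CN(C)C[C@H]1C(=O)O[C@@H](/C=C(\C)C[C@H](OC(C)=O)/C=C(\C)CC/C=C(\C)I)[C@@H]1[C@@H]2CO2
F9 | step 12 | (R)-5-[(tert-butyldimethylsilyl)oxy]-3-[(4,4,5,5-tetramethyl-1,3,2-dioxaborolan-2-yl)methyl]-5,6-dihydro-2H-pyran-2-one | O=C1OC[C@H](O[Si](C)(C)C(C)(C)C)C=C1CB2OC(C)(C)C(C)(C)O2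
F10 | step 5 | ethyl (2E,6E)-5-hydroxy-3,7-dimethyldodeca-2,6-dien-10-ynoate (racemic) | CCOC(=O)/C=C(\C)CC(O)/C=C(\C)CCC#CC
F11 | step 5 | ethyl (2E,6E)-3,7-dimethyl-5-oxododeca-2,6-dien-10-ynoate | CCOC(=O)/C=C(\C)CC(=O)/C=C(\C)CCC#CC
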